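## Structural features

Sideroxylonal C is a 2-aryl-3,4-dialkyl-3,4-dihydro-2H-chromene. A fully substituted benzene ring A is fused through C4a and C8a to the pyran ring B (O1, C2, C3, C4), and a second fully substituted benzene, ring C, is attached to C2 through C1′. Rings A and C are both 2,4-diformylphloroglucinol units, one oxygen of ring A being O1, so the molecule carries five free phenols and four aldehydes, each aldehyde lying between two oxygen-bearing carbons. The stereocentres C2 (aryl), C3 (isopropyl) and C4 (isobutyl) are contiguous and all-trans (2R,3R,4R), which allows all three substituents to be equatorial on the half-chair of ring B; this is also the most stable arrangement. The fragile points are the formyl phenols (base, oxidants, hydrogenation) and above all the O1–C2 bond: C2 is a benzylic carbon stabilised by the three ortho/para oxygens of ring C, and O1 becomes a vinylogous carboxylate leaving group once ring A carries its formyl groups, so acids can open ring B. The real difficulty is to set three adjacent stereocentres that bear only carbon substituents, in the absolute sense, while eight oxygen functions and four aldehyde carbons are carried along. The key step uses the fact that C2 is an aldehyde-level carbon bonded to O1, to ring C and to C3, and that the isopropyl group on C3 can be read as a reduced prop-1-en-2-yl group, the trace of a 2-methylprop-1-enyl unit that has attacked a cation through C3. The phenolic O1, an aldehyde equivalent of ring C and that alkene can therefore be joined in one cationic event that forms O1–C2 and C2–C3, closes ring B and lets the existing centre C4 dictate C3 and C2. The only ring positions without oxygen (C6, C8, C3′, C5′) are exactly the four formyl positions, so they can be held as C–Br bonds while the cationic chemistry is done.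

## Logic of the disconnections

18 ⇒ 17. The five O–CH3 bonds (on O5, O7, O2′, O4′, O6′) are cut last. Free phenols beside aldehydes would not survive organolithium or cationic steps, whereas methyl ethers survive every step of the route. The gain is that all earlier steps can ignore phenol acidity. The demand is one exhaustive dealkylation that must not ionise O1–C2, which is why it is placed after four formyl groups have made both rings electron-poor.

17 ⇒ 14. The four aryl–CHO bonds (C6, C8, C3′, C5′) are traced back to four aryl–Br bonds. These are the only nucleophilic ring positions; as bromides they are blocked during the cationic steps and can be formylated under basic conditions, without any Lewis acid near the labile O1–C2 bond. Four sensitive aldehydes disappear in one operation. The forward step must achieve a fourfold halogen–metal exchange in which each aryl anion is flanked by two ether oxygens.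

14 ⇒ 13. The isopropyl group on C3 is traced to a prop-1-en-2-yl group, the group a cation–alkene cyclisation leaves behind. No skeletal bond is cut. The forward step must saturate a 1,1-disubstituted alkene without touching four C–Br bonds or the benzylic O1–C2 bond.

13 ⇒ 8 + 11. O1–C2 and C2–C3 are cut together. C2 is at the aldehyde level and lies between a phenol oxygen and an alkene carbon, so an oxocarbenium–alkene closure makes both bonds, ring B and the centres C2 and C3 in one step. The problem falls apart into a phenol with a single stereocentre (8) and an achiral aldehyde equivalent (11). The forward step must attack through oxygen first and carbon second, must not attack any ring position, and must relay C4 to C3 and C2.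

11 ⇒ 10 ⇒ 9. The two acetal C–O bonds and then the two C–Br bonds on ring C are removed. The acetal is the ionisable form of the aldehyde; the bromines keep ring C from attacking its own cation and are the latent formyl groups. Both steps are simple functionalisations of a commercial aldehyde.

8 ⇒ 7. The side-chain C=C bond is cut in the sense of an alkylidene exchange (isopropylidene back to ethylidene). A sigmatropic shift with chirality transfer can only deliver a 1,2-disubstituted alkene, so the trisubstituted alkene must be made afterwards. The forward exchange has to work next to a congested benzylic centre without moving the double bond.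

7 ⇒ 6. The two C–Br bonds on ring A are removed. They are introduced at the two remaining ring positions, which are the most nucleophilic sites of the molecule. The forward step must brominate the ring faster than the alkene.

6 ⇒ 4. The C(aryl)–C4 bond is cut; an ortho-allyl phenol is the retron of an aromatic [3,3] shift. The carbon stereocentre is thereby exchanged for a C–O stereocentre, which is much easier to make. The forward step must pass through a single chair so that the configuration is transferred faithfully.

4 ⇒ 2 + 3. The aryl O–C bond is cut, giving a commercial phenol and a secondary allylic alcohol. The forward etherification must proceed with clean inversion and without allylic transposition.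

2 ⇒ 1. The carbinol C–H bond is cut, giving a commercial enone. The forward step is a catalytic enantioselective reduction and is the only source of absolute configuration in the route.

## Other disconnections considered

Alternative 1: Ring A is cut at C5–C6 and C8–C8a and is built from dimethyl 3-oxopentanedioate A1 and the alkylmalonate A2, which already carries C3, C4 and C2 (as a dimethyl acetal). In the forward step the two α-carbons of A1 are acylated by the two ester groups of A2 and the ring aromatises by enolisation to the phloroglucinol diester A3. In its favour: the two formyl carbons of ring A are present from the start at the carboxyl level, so ring A needs neither blocking groups nor late formylation, and on this point it is better than the chosen plan. The C3/C4 pair is set on an open chain, which is equal in difficulty to the cyclic relay used here. Against it: a monosubstituted malonate is deprotonated under the basic conditions and then no longer behaves as an acylating agent, so forcing conditions would be needed, and the branched substituent next to the malonate carbon hinders both acylations. If the C4 centre of A2 were made by conjugate addition, reversal of that addition under hot base would endanger it. The key step forms no stereocentre, does not close ring B and does not attach ring C; after it, the pyran must be closed, ring C joined to C2 by a Friedel–Crafts step, ring C formylated twice and two hydrogen-bonded esters reduced to aldehydes without over-reduction. On mechanism, an anionic condensation that builds an arene compares with a cationic cyclisation that builds ring B and two stereocentres. On step economy the alternative is clearly longer.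

Alternative 2: The cuts are C4–C4a and O1–C2. Phloroglucinol A4 adds through a ring carbon to the β-carbon of the enal A5 (the self-condensation dimer of a five-carbon aldehyde) under iminium activation by a chiral primary amine salt, and the neighbouring phenol closes the lactol A6. In its favour: A5 contains all nine aliphatic carbons, no protecting group is needed, and C2 emerges at the lactol level, ready to take up a second molecule of A4 under thermodynamic control. In step economy this is the best of all four plans. C3 is α to a masked aldehyde and can be equilibrated to trans, which the chosen plan cannot offer. C2 is set under thermodynamic control in both plans, so they are equal on that point. Against it: α-branched enals are reluctant iminium substrates, and here the α-substituent is an isopropyl group; the addition of an electron-rich arene can be reversible, which would erode the enantiomeric purity; A4 has three equivalent nucleophilic carbons and can react more than once. The unprotected bis-phloroglucinol chromane that must then be formylated four times is the most acid-labile and oxidation-prone form of the skeleton. The absolute configuration would rest on an untested catalyst–substrate pairing, whereas the chosen plan takes it from a ketone reduction and a sigmatropic transfer.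

Alternative 3: The cuts are O1–C8a and C4–C4a. Fluoride releases an aryne from the silylaryl triflate A7; the alkoxide of the hydroxy enoate A8 adds to it and the resulting aryl anion adds to the enoate β-carbon, giving A9. In its favour: C2, C3 and ring C are assembled beforehand by open-chain aldol-type chemistry, which fixes the C2 configuration more securely than a cyclisation does and is a point on which it is better. The methoxy group next to the aryne directs the oxygen to C8a and the anion to C4a, and no halogen blocking groups are needed in the annulation, so on regiocontrol it is equal to the chosen plan. Against it: the hindered benzylic alkoxide of A8 can fragment in a vinylogous retro-aldol sense, and its γ-hydrogen (on the future C3) is acidic, so C3 may epimerise. The aryl anion may be protonated before it cyclises, and C4 would be set under uncertain kinetic control. The ester side chain of A9 must still be turned into isobutyl (about three steps), and all four formyl groups must be introduced at the end on an unblocked, acid-sensitive 2-arylchromane. A7 and A8 each need several steps. The alternative forms one stereocentre in its key step against two here, relies on anionic rather than cationic ring closure, and is longer overall.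

Key step: step 8

Remark on the chemistry: ring C enters the key step with bromine at both free positions (compounds 10, 11, 13). Only spectator atoms change, and the skeletons of the two partners and of the product and the two bonds formed stay the same. Ring C is thereby protected from Friedel–Crafts attack by its own cation, and all four formyl groups can be introduced in one basic operation, so no Lewis-acid formylation is needed on the labile 2-arylchromane.

## Route

Step 1
Reactants: 1 (3E)-6-methylhept-3-en-2-one
Product: 2 (2R,3E)-6-methylhept-3-en-2-ol
Conditions: (S)-2-methyl-CBS-oxazaborolidine (0.1 equiv), catecholborane (1.5 equiv), toluene, −78 °C; aq. NaOH work-up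
Reagents that add atoms: none
Why: Corey–Bakshi–Shibata reduction; with the alkenyl group as the large and methyl as the small substituent the (S)-catalyst should deliver hydride to give the (R)-carbinol, and catecholborane at −78 °C avoids hydroboration and 1,4-reduction.

Step 2
Reactants: 2 (2R,3E)-6-methylhept-3-en-2-ol; 3 3,5-dimethoxyphenol
Product: 4 1,3-dimethoxy-5-{[(2S,3E)-6-methylhept-3-en-2-yl]oxy}benzene
Conditions: PPh3, DIAD, toluene, 0 °C → rt
Reagents that add atoms: none
Why: Mitsunobu etherification; SN2 displacement of the oxyphosphonium group by the phenol inverts C2 of the chain to (S), and the non-polar solvent should suppress ionisation and SN2′ attack.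

Step 3
Reactants: 4 1,3-dimethoxy-5-{[(2S,3E)-6-methylhept-3-en-2-yl]oxy}benzene
Product: 6 3,5-dimethoxy-2-[(2E,4R)-6-methylhept-2-en-4-yl]phenol, via ortho-dienone 5 (not isolated)
Conditions: PhNEt2, 180 °C, sealed tube
Reagents that add atoms: none
Why: aromatic Claisen rearrangement; the suprafacial [3,3] shift through a chair with the methyl group equatorial should transfer the (S) C–O centre to the (R) benzylic C–C centre and give the (E)-alkene, after which dienone 5 enolises. The two ortho positions are equivalent; any (Z)-isomer carries the opposite configuration and should be removed before step 5.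

Step 4
Reactants: 6 3,5-dimethoxy-2-[(2E,4R)-6-methylhept-2-en-4-yl]phenol
Product: 7 2,4-dibromo-3,5-dimethoxy-6-[(2E,4R)-6-methylhept-2-en-4-yl]phenol
Conditions: NBS (2.05 equiv), CH2Cl2, −78 → 0 °C
Reagents that add atoms: N-bromosuccinimide, O=C1CCC(=O)N1Br
Why: electrophilic aromatic bromination; the two remaining positions of the phloroglucinol-type ring should react far faster than the 1,2-disubstituted alkene at low temperature, and the bromines serve as blocking groups and latent formyl groups.

Step 5
Reactants: 7 2,4-dibromo-3,5-dimethoxy-6-[(2E,4R)-6-methylhept-2-en-4-yl]phenol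
Product: 8 2,4-dibromo-6-[(4R)-2,6-dimethylhept-2-en-4-yl]-3,5-dimethoxyphenol
Conditions: second-generation Hoveyda–Grubbs catalyst RuCl2(H2IMes)(=CH-C6H4-2-O-i-Pr) (5–10 mol%), 2-methylbut-2-ene (large excess), CH2Cl2, 40 °C, sealed tube
Reagents that add atoms: 2-methylbut-2-ene, CC=C(C)C
Why: olefin cross-metathesis; the ethylidene end of the propenyl group is exchanged for isopropylidene, driven by the excess of 2-methylbut-2-ene and the loss of but-2-ene, and the benzylic stereocentre is not involved.

Step 6
Reactants: 9 2,4,6-trimethoxybenzaldehyde
Product: 10 3,5-dibromo-2,4,6-trimethoxybenzaldehyde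
Conditions: NBS (2.2 equiv), MeCN, 0 °C → rt
Reagents that add atoms: N-bromosuccinimide, O=C1CCC(=O)N1Br
Why: electrophilic aromatic bromination at the two positions that are each flanked by two methoxy groups and meta to the formyl group.

Step 7
Reactants: 10 3,5-dibromo-2,4,6-trimethoxybenzaldehyde
Product: 11 1,3-dibromo-5-(dimethoxymethyl)-2,4,6-trimethoxybenzene
Conditions: HC(OMe)3, MeOH, TsOH·H2O (cat.), 50 °C; Et3N quench
Reagents that add atoms: trimethyl orthoformate, COC(OC)OC; methanol, CO
Why: acid-catalysed acetalisation driven to completion by the orthoformate as dehydrating agent.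

Step 8
Reactants: 8 2,4-dibromo-6-[(4R)-2,6-dimethylhept-2-en-4-yl]-3,5-dimethoxyphenol; 11 1,3-dibromo-5-(dimethoxymethyl)-2,4,6-trimethoxybenzene
Product: 13 (2R,3S,4R)-6,8-dibromo-2-(3,5-dibromo-2,4,6-trimethoxyphenyl)-5,7-dimethoxy-4-(2-methylpropyl)-3-(prop-1-en-2-yl)-3,4-dihydro-2H-chromene, via mixed aryl methyl acetal 12 (not isolated)
Conditions: 11 (1.5 equiv), Me3SiOTf (3 equiv), 2,6-di-tert-butyl-4-methylpyridine (3.5 equiv), 4 Å MS, CH2Cl2 (0.02 M), −78 → −30 °C
Reagents that add atoms: none
Why: Me3SiOTf ionises 11 to a methoxycarbenium ion that the phenol oxygen of 8 captures to give mixed acetal 12; silylation of the more basic methoxy oxygen of 12 then expels Me3SiOMe and leaves the O-aryl oxocarbenium ion O1=C2 (bond O1–C2). The tethered 2-methylpropenyl group attacks C2 through its less substituted carbon C3 (bond C2–C3), and the positive charge developing on the CMe2 carbon is discharged by loss of a methyl proton to the hindered pyridine, which leaves the prop-1-en-2-yl group. The closest known reactions are the oxonium-ene (Prins) cyclisation of 4-en-1-ols with aldehydes or acetals to 2,3-trans-tetrahydropyrans and the generation of aryl oxocarbenium ions from O-aryl O-methyl acetals in oxa-Povarov chemistry. Ring B closes as a six-membered ring with the oxocarbenium bond inside the new ring and the alkene bond outside it (exo with respect to the alkene). C3 is controlled by allylic 1,3-strain: the cis-methyl group of the alkene holds the C4–H bond in the alkene plane, so ring A and the isobutyl group lie on opposite faces, and the tethered electrophile can arrive only from the ring A face, in a chair that has the isobutyl group and the alkene unit equatorial, which gives 3,4-trans. C2 is controlled by the (E)-geometry of the oxocarbenium ion, which places ring C equatorial and gives 2,3-trans; because O1–C2 can re-ionise, the all-equatorial isomer is also the thermodynamic sink. The step needs attack by oxygen and then by the alkene instead of Friedel–Crafts attack, and this is secured by bromine at every free position of both rings and by the methyl ether on the C5 oxygen, which leaves only one phenol able to react. The excess of hindered base keeps the medium free of triflic acid, so that the phenol should not add across its own alkene and the product alkene should not be re-protonated.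

Step 9
Reactants: 13 (2R,3S,4R)-6,8-dibromo-2-(3,5-dibromo-2,4,6-trimethoxyphenyl)-5,7-dimethoxy-4-(2-methylpropyl)-3-(prop-1-en-2-yl)-3,4-dihydro-2H-chromene
Product: 14 (2R,3R,4R)-6,8-dibromo-2-(3,5-dibromo-2,4,6-trimethoxyphenyl)-5,7-dimethoxy-4-(2-methylpropyl)-3-(propan-2-yl)-3,4-dihydro-2H-chromene
Conditions: TsNHNH2 (excess, in portions), NaOAc, DME/H2O, 85 °C
Reagents that add atoms: none
Why: diimide reduction; concerted syn transfer of two hydrogens to the 1,1-disubstituted alkene should leave the four C–Br bonds and the benzylic O1–C2 bond untouched, which hydrogenation over palladium would not guarantee. No stereocentre is formed, and the descriptor of C3 changes from S to R only because the substituent priority changes.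

Step 10
Reactants: 14 (2R,3R,4R)-6,8-dibromo-2-(3,5-dibromo-2,4,6-trimethoxyphenyl)-5,7-dimethoxy-4-(2-methylpropyl)-3-(propan-2-yl)-3,4-dihydro-2H-chromene
Product: 17 (2R,3R,4R)-2-(3,5-diformyl-2,4,6-trimethoxyphenyl)-5,7-dimethoxy-4-(2-methylpropyl)-3-(propan-2-yl)-3,4-dihydro-2H-chromene-6,8-dicarbaldehyde, via tetralithio arene 15 (not isolated), via tetrakis(lithium aminoalkoxide) 16 (not isolated)
Conditions: t-BuLi (8.5 equiv), THF, −78 °C; DMF (excess), −78 → 0 °C; 0.5 M aq. HCl, 0 °C
Reagents that add atoms: N,N-dimethylformamide, CN(C)C=O
Why: bromine–lithium exchange followed by formylation with DMF; each aryllithium site of 15 is flanked by two ether oxygens that stabilise it, and the tetrahedral adducts 16 mask the new carbonyl groups until the acidic work-up. All four formyl groups are thus introduced under basic conditions, without a Lewis acid that could ionise O1–C2.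

Step 11
Reactants: 17 (2R,3R,4R)-2-(3,5-diformyl-2,4,6-trimethoxyphenyl)-5,7-dimethoxy-4-(2-methylpropyl)-3-(propan-2-yl)-3,4-dihydro-2H-chromene-6,8-dicarbaldehyde
Product: 18 sideroxylonal C, (2R,3R,4R)-2-(3,5-diformyl-2,4,6-trihydroxyphenyl)-5,7-dihydroxy-4-(2-methylpropyl)-3-(propan-2-yl)-3,4-dihydro-2H-chromene-6,8-dicarbaldehyde
Conditions: BBr3 (15 equiv), CH2Cl2, −78 → 0 °C; ice-water
Reagents that add atoms: none
Why: Lewis-acid cleavage of aryl methyl ethers; every methoxy group is ortho to a formyl group, so each cleavage is chelation-assisted. The two formyl groups on ring C destabilise a cation at C2, so O1–C2 should survive, and reclosure after any ionisation would return the all-equatorial isomer.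

## Compound list

1 | (3E)-6-methylhept-3-en-2-one | CC(=O)/C=C/CC(C)C | starting material
2 | (2R,3E)-6-methylhept-3-en-2-ol | C[C@@H](O)/C=C/CC(C)C | intermediate
3 | 3,5-dimethoxyphenol | COc1cc(O)cc(OC)c1 | starting material
4 | 1,3-dimethoxy-5-{[(2S,3E)-6-methylhept-3-en-2-yl]oxy}benzene | C[C@H](Oc1cc(OC)cc(OC)c1)/C=C/CC(C)C | intermediate
5 | (6R)-3,5-dimethoxy-6-[(2E,4R)-6-methylhept-2-en-4-yl]cyclohexa-2,4-dien-1-one (configuration at C6 as expected from the chair) | O=C1C=C(OC)C=C(OC)[C@H]1[C@H](CC(C)C)/C=C/C | intermediate (not isolated)
6 | 3,5-dimethoxy-2-[(2E,4R)-6-methylhept-2-en-4-yl]phenol | CC(C)C[C@H](/C=C/C)c1c(O)cc(OC)cc1OC | intermediate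
7 | 2,4-dibromo-3,5-dimethoxy-6-[(2E,4R)-6-methylhept-2-en-4-yl]phenol | CC(C)C[C@H](/C=C/C)c1c(O)c(Br)c(OC)c(Br)c1OC | intermediate
8 | 2,4-dibromo-6-[(4R)-2,6-dimethylhept-2-en-4-yl]-3,5-dimethoxyphenol | CC(C)C[C@H](C=C(C)C)c1c(O)c(Br)c(OC)c(Br)c1OC | intermediate
9 | 2,4,6-trimethoxybenzaldehyde | COc1cc(OC)c(C=O)c(OC)c1 | starting material
10 | 3,5-dibromo-2,4,6-trimethoxybenzaldehyde | COc1c(Br)c(OC)c(C=O)c(OC)c1Br | intermediate
11 | 1,3-dibromo-5-(dimethoxymethyl)-2,4,6-trimethoxybenzene | COC(OC)c1c(OC)c(Br)c(OC)c(Br)c1OC | intermediate
12 | 1,3-dibromo-5-[{2,4-dibromo-6-[(4R)-2,6-dimethylhept-2-en-4-yl]-3,5-dimethoxyphenoxy}(methoxy)methyl]-2,4,6-trimethoxybenzene (both epimers at the acetal carbon) | CC(C)C[C@H](C=C(C)C)c1c(OC(OC)c2c(OC)c(Br)c(OC)c(Br)c2OC)c(Br)c(OC)c(Br)c1OC | intermediate (not isolated)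
13 | (2R,3S,4R)-6,8-dibromo-2-(3,5-dibromo-2,4,6-trimethoxyphenyl)-5,7-dimethoxy-4-(2-methylpropyl)-3-(prop-1-en-2-yl)-3,4-dihydro-2H-chromene | CC(C)C[C@H]1c2c(OC)c(Br)c(OC)c(Br)c2O[C@@H](c2c(OC)c(Br)c(OC)c(Br)c2OC)[C@@H]1C(C)=C | intermediate
14 | (2R,3R,4R)-6,8-dibromo-2-(3,5-dibromo-2,4,6-trimethoxyphenyl)-5,7-dimethoxy-4-(2-methylpropyl)-3-(propan-2-yl)-3,4-dihydro-2H-chromene | CC(C)C[C@H]1c2c(OC)c(Br)c(OC)c(Br)c2O[C@@H](c2c(OC)c(Br)c(OC)c(Br)c2OC)[C@@H]1C(C)C | intermediate
15 | (2R,3R,4R)-6,8-dilithio-2-(3,5-dilithio-2,4,6-trimethoxyphenyl)-5,7-dimethoxy-4-(2-methylpropyl)-3-(propan-2-yl)-3,4-dihydro-2H-chromene | CC(C)C[C@H]1c2c(OC)c([Li])c(OC)c([Li])c2O[C@@H](c2c(OC)c([Li])c(OC)c([Li])c2OC)[C@@H]1C(C)C | intermediate (not isolated)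
16 | fourfold DMF adduct of 15: (2R,3R,4R) core as in 14 with a CH(OLi)NMe2 group on each of C6, C8, C3′ and C5′ (aminal carbons as mixtures) | CC(C)C[C@H]1c2c(OC)c(C(O[Li])N(C)C)c(OC)c(C(O[Li])N(C)C)c2O[C@@H](c2c(OC)c(C(O[Li])N(C)C)c(OC)c(C(O[Li])N(C)C)c2OC)[C@@H]1C(C)C | intermediate (not isolated)
17 | (2R,3R,4R)-2-(3,5-diformyl-2,4,6-trimethoxyphenyl)-5,7-dimethoxy-4-(2-methylpropyl)-3-(propan-2-yl)-3,4-dihydro-2H-chromene-6,8-dicarbaldehyde | CC(C)C[C@H]1c2c(OC)c(C=O)c(OC)c(C=O)c2O[C@@H](c2c(OC)c(C=O)c(OC)c(C=O)c2OC)[C@@H]1C(C)C | intermediate
18 | sideroxylonal C, (2R,3R,4R)-2-(3,5-diformyl-2,4,6-trihydroxyphenyl)-5,7-dihydroxy-4-(2-methylpropyl)-3-(propan-2-yl)-3,4-dihydro-2H-chromene-6,8-dicarbaldehyde | CC(C)C[C@H]1c2c(O)c(C=O)c(O)c(C=O)c2O[C@@H](c2c(O)c(C=O)c(O)c(C=O)c2O)[C@@H]1C(C)C | target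

## Step count and least certain steps

Total: 11 steps (steps 1–5 and 8–11 in the main line, steps 6–7 in the branch to 11). Longest linear sequence: 9 steps (1 to 18 through steps 1–5 and 8–11).

Step 8 (key step). The most likely failures are protonation of the trisubstituted alkene followed by capture by the neighbouring phenol (closure to a 2,2-dimethylchromane), slow ionisation of the congested mixed acetal, and loss of C3 selectivity if the C–C bond forms intermolecularly before the O–C tether exists, so that the chair no longer applies. Fallback, setting out from 8 and 10 and returning at 13: the bond order is reversed. An Me2AlCl-promoted carbonyl-ene reaction between the alkene of 8 (held as its aluminium phenoxide) and aldehyde 10 should form C2–C3 and the prop-1-en-2-yl group and give (2S,3R)-3-(3,5-dibromo-2-hydroxy-4,6-dimethoxyphenyl)-1-(3,5-dibromo-2,4,6-trimethoxyphenyl)-5-methyl-2-(prop-1-en-2-yl)hexan-1-ol F1 as a mixture at C1. Mild acid-catalysed cyclodehydration (camphorsulfonic acid, CH2Cl2, 0 °C) then closes O1–C2 through the benzylic cation under thermodynamic control and gives 13.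

Step 5. The propenyl group sits next to a fully substituted benzylic carbon, so turnover may be slow, and ruthenium hydride species formed on catalyst decay could move the double bond into conjugation with ring A, which would erase the C4 stereocentre. Fallback, setting out from 7 and returning at 8: the phenol is silylated (TBSOTf, 2,6-lutidine) to tert-butyl{2,4-dibromo-3,5-dimethoxy-6-[(2E,4R)-6-methylhept-2-en-4-yl]phenoxy}dimethylsilane F2. Oxidative cleavage of the alkene (OsO4 cat., NaIO4, 2,6-lutidine, dioxane/H2O) gives (2S)-2-{3,5-dibromo-2-[(tert-butyldimethylsilyl)oxy]-4,6-dimethoxyphenyl}-4-methylpentanal F3, in which the twisted, doubly ortho-substituted aryl group should slow enolisation. A Wittig reaction with Ph3P=C(CH3)2 at −78 °C gives tert-butyl{2,4-dibromo-6-[(4R)-2,6-dimethylhept-2-en-4-yl]-3,5-dimethoxyphenoxy}dimethylsilane F4, and n-Bu4NF releases 8.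

Step 10. The fourfold exchange may stop short, or partly lithiated intermediates may be protonated, so that formyl groups are missing; deprotonation at the benzylic C2–H by the excess base is a further risk. Fallback, setting out from 14 and returning at 17: a fourfold Suzuki–Miyaura coupling (K[CH2=CHBF3], Pd(OAc)2, SPhos, K3PO4, toluene/H2O, 90 °C) should give (2R,3R,4R)-6,8-diethenyl-2-(3,5-diethenyl-2,4,6-trimethoxyphenyl)-5,7-dimethoxy-4-(2-methylpropyl)-3-(propan-2-yl)-3,4-dihydro-2H-chromene F5. Oxidative cleavage of the four vinyl groups (OsO4 cat., NaIO4, 2,6-lutidine) then gives 17 without any organolithium.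

Step 11. BBr3 may ionise O1–C2 (ring opening and elimination towards a C2=C3 alkene), may leave the two methoxy groups that lie between two formyl groups uncleaved, or may convert formyl groups into dibromomethyl groups on long exposure. Fallback, setting out from 17 and returning at 18: the polarity of the deprotection is reversed. A thiolate (NaSEt in DMF, 100–120 °C) removes the methyl groups by SN2 attack at carbon in the absence of any Lewis acid, so the O1–C2 bond is not activated; no new compound is made on this way (F0). Its own weakness is that each phenoxide formed slows the next dealkylation.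

Step 3. Chirality transfer may be incomplete: the chair with the methyl group axial gives the (Z)-alkene with the opposite configuration at the benzylic carbon, and ionisation and recombination of the secondary allylic ether at 180 °C would racemise it; SN2′ attack in step 2 would feed in a regioisomeric ether. Fallback, setting out from 2 and 3 and returning at 6: alcohol 2 is esterified with retention to (2R,3E)-6-methylhept-3-en-2-yl pyridine-2-carboxylate F6, and phenol 3 is protected (MOMCl, i-Pr2NEt) as 1,3-dimethoxy-5-(methoxymethoxy)benzene F7. Ortho-lithiation of F7 between the two different oxygens (n-BuLi), transmetalation (MgBr2·OEt2) and copper-mediated anti-SN2′ substitution of F6 (CuBr·SMe2, THF, −40 °C) should give 1,5-dimethoxy-3-(methoxymethoxy)-2-[(2E,4R)-6-methylhept-2-en-4-yl]benzene F8. Acid methanolysis (HCl, MeOH) then gives 6. This way needs neither the Mitsunobu step nor heating.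

## Further compounds

F1 | step 8 | (2S,3R)-3-(3,5-dibromo-2-hydroxy-4,6-dimethoxyphenyl)-1-(3,5-dibromo-2,4,6-trimethoxyphenyl)-5-methyl-2-(prop-1-en-2-yl)hexan-1-ol (C1 epimers) | CC(C)C[C@@H](c1c(O)c(Br)c(OC)c(Br)c1OC)[C@@H](C(C)=C)C(O)c1c(OC)c(Br)c(OC)c(Br)c1OC
F2 | step 5 | tert-butyl{2,4-dibromo-3,5-dimethoxy-6-[(2E,4R)-6-methylhept-2-en-4-yl]phenoxy}dimethylsilane | CC(C)C[C@H](/C=C/C)c1c(O[Si](C)(C)C(C)(C)C)c(Br)c(OC)c(Br)c1OC
F3 | step 5 | (2S)-2-{3,5-dibromo-2-[(tert-butyldimethylsilyl)oxy]-4,6-dimethoxyphenyl}-4-methylpentanal | CC(C)C[C@H](C=O)c1c(O[Si](C)(C)C(C)(C)C)c(Br)c(OC)c(Br)c1OC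
F4 | step 5 | tert-butyl{2,4-dibromo-6-[(4R)-2,6-dimethylhept-2-en-4-yl]-3,5-dimethoxyphenoxy}dimethylsilane | CC(C)C[C@H](C=C(C)C)c1c(O[Si](C)(C)C(C)(C)C)c(Br)c(OC)c(Br)c1OC
F5 | step 10 | (2R,3R,4R)-6,8-diethenyl-2-(3,5-diethenyl-2,4,6-trimethoxyphenyl)-5,7-dimethoxy-4-(2-methylpropyl)-3-(propan-2-yl)-3,4-dihydro-2H-chromene | CC(C)C[C@H]1c2c(OC)c(C=C)c(OC)c(C=C)c2O[C@@H](c2c(OC)c(C=C)c(OC)c(C=C)c2OC)[C@@H]1C(C)C
F0 | step 11 | none | none
F6 | step 3 | (2R,3E)-6-methylhept-3-en-2-yl pyridine-2-carboxylate | C[C@@H](OC(=O)c1ccccn1)/C=C/CC(C)C
F7 | step 3 | 1,3-dimethoxy-5-(methoxymethoxy)benzene | COCOc1cc(OC)cc(OC)c1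
F8 | step 3 | 1,5-dimethoxy-3-(methoxymethoxy)-2-[(2E,4R)-6-methylhept-2-en-4-yl]benzene | CC(C)C[C@H](/C=C/C)c1c(OCOC)cc(OC)cc1OC
A1 | alternative 1 | dimethyl 3-oxopentanedioate | COC(=O)CC(=O)CC(=O)OC
A2 | alternative 1 | dimethyl 2-[(4R,5R)-6,6-dimethoxy-2-methyl-5-(propan-2-yl)hexan-4-yl]propanedioate | COC(OC)[C@H](C(C)C)[C@@H](CC(C)C)C(C(=O)OC)C(=O)OC
A3 | alternative 1 | dimethyl 5-[(4R,5R)-6,6-dimethoxy-2-methyl-5-(propan-2-yl)hexan-4-yl]-2,4,6-trihydroxybenzene-1,3-dicarboxylate | COC(OC)[C@H](C(C)C)[C@@H](CC(C)C)c1c(O)c(C(=O)OC)c(O)c(C(=O)OC)c1O
A4 | alternative 2 | benzene-1,3,5-triol (phloroglucinol) | Oc1cc(O)cc(O)c1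
A5 | alternative 2 | (2E)-5-methyl-2-(propan-2-yl)hex-2-enal | CC(C)C/C=C(/C=O)C(C)C
A6 | alternative 2 | (3R,4R)-4-(2-methylpropyl)-3-(propan-2-yl)chromane-2,5,7-triol (anomers at C2) | CC(C)C[C@H]1c2c(O)cc(O)cc2OC(O)[C@@H]1C(C)C
A7 | alternative 3 | 3,5-dimethoxy-2-(trimethylsilyl)phenyl trifluoromethanesulfonate | COc1cc(OC)c([Si](C)(C)C)c(OS(=O)(=O)C(F)(F)F)c1
A8 | alternative 3 | ethyl (2E,4R,5R)-5-hydroxy-4-(propan-2-yl)-5-(2,4,6-trimethoxyphenyl)pent-2-enoate | CCOC(=O)/C=C/[C@@H](C(C)C)[C@@H](O)c1c(OC)cc(OC)cc1OC
A9 | alternative 3 | ethyl 2-[(2R,3R,4R)-5,7-dimethoxy-3-(propan-2-yl)-2-(2,4,6-trimethoxyphenyl)chroman-4-yl]acetate | CCOC(=O)C[C@H]1c2c(OC)cc(OC)cc2O[C@@H](c2c(OC)cc(OC)cc2OC)[C@@H]1C(C)C
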